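**Assumption:** 1, 4 and 5 are taken as catalogue compounds, and the catalyst enantiomer that opens the Re face of the cation in step 4 is assigned by a test reaction (ECD or X-ray of 9).

**Retrosynthetic overview**
1. Ring formed first: the pyran of the acetyl-bearing half, from phenol 1 and prenal 2, giving chromene 3.
2. Partner: phenol 4 is O-propargylated with 5 (giving 6) and reduced to the racemic benzylic alcohol 7.
3. Key disconnection: the C3–CH(CH3) bond, made by a chiral-acid-catalysed enantioconvergent cation–olefin coupling of 7 (via cation 8) with 3, giving 9 and setting the only stereocentre.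
4. Ring formed last: the second pyran, by propargyl Claisen/oxa-6π of 9 (via 10 and 11), giving target 12.
5. The second pyran is closed after the coupling so that 3 is the only chromene olefin present when the cation is generated.

**Step 1**
Reactants: 1 1-(2,4-dihydroxy-6-methoxyphenyl)ethan-1-one; 2 3-methylbut-2-enal (prenal)
Product: 3 1-(5-hydroxy-7-methoxy-2,2-dimethyl-2H-chromen-6-yl)ethan-1-one
Conditions: 2 (1.5 equiv), ethylenediammonium diacetate (20 mol %), PhMe, 110 °C, Dean–Stark
Reagents that add atoms: none
Why: Formal [3+3] chromenylation (Knoevenagel-type condensation at the ring carbon between the two hydroxyls, then oxa-6π electrocyclisation of the ortho-quinone methide), in which the acetyl-chelated 2-OH stays as the hydrogen-bonded phenol and the free 4-OH becomes the ring oxygen.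

**Step 2**
Reactants: 4 1-(4-hydroxy-2,6-dimethoxyphenyl)ethan-1-one; 5 3-chloro-3-methylbut-1-yne
Product: 6 1-[2,6-dimethoxy-4-(2-methylbut-3-yn-2-yloxy)phenyl]ethan-1-one
Conditions: 5 (1.5 equiv), K2CO3 (2 equiv), KI (10 mol %), CuI (5 mol %), acetone, 56 °C
Reagents that add atoms: none
Why: Copper/iodide-assisted Williamson-type O-alkylation of the acidic para-acyl phenoxide by the tertiary propargylic chloride, which leaves the ketone untouched.

**Step 3**
Reactants: 6 1-[2,6-dimethoxy-4-(2-methylbut-3-yn-2-yloxy)phenyl]ethan-1-one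
Product: 7 rac-1-[2,6-dimethoxy-4-(2-methylbut-3-yn-2-yloxy)phenyl]ethan-1-ol
Conditions: NaBH4 (1.5 equiv), MeOH, 0 °C to rt; NaHCO3 work-up, Et3N-deactivated silica
Reagents that add atoms: none
Why: Borohydride reduction of the aryl methyl ketone with alkyne and aryl ether inert, and the racemic carbinol centre is erased again in step 4, so no control is needed here.

**Step 4**
Reactants: 3 1-(5-hydroxy-7-methoxy-2,2-dimethyl-2H-chromen-6-yl)ethan-1-one; 7 rac-1-[2,6-dimethoxy-4-(2-methylbut-3-yn-2-yloxy)phenyl]ethan-1-ol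
Product: 9 1-{3-[(1S)-1-[2,6-dimethoxy-4-(2-methylbut-3-yn-2-yloxy)phenyl]ethyl]-5-hydroxy-7-methoxy-2,2-dimethyl-2H-chromen-6-yl}ethan-1-one, via benzylic cation 8 (not isolated)
Conditions: 3 (2.5 equiv, excess recovered), IDPi (imidodiphosphorimidate from two like-handed 3,3′-bis[3,5-bis(trifluoromethyl)phenyl]-BINOL units, P=NTf core; 3 mol %, used as whichever enantiomer delivers the (S)-product), 5 Å MS, PhMe, −40 °C, 7 added by syringe pump over 6 h; Et3N quench
Reagents that add atoms: none
Why: Proposed new method: confined-IDPi-catalysed enantioconvergent dehydrative C3-benzylation of a 2H-chromene, in which the acid ionises racemic 7 to the planar trialkoxy-stabilised cation 8, held as a contact ion pair in the chiral anion's pocket so that only its Re face (Ar > CH3 > H) is open, C3 of 3 (the β-carbon of a trioxygenated styrene and the only alkene nucleophile present) adds there, and the resulting C4 benzylic cation loses the C3 proton to the anion, which restores the chromene and the acid and gives (S)-9; the closest known reaction type is chiral Brønsted acid (phosphoric acid or IDPi) catalysed enantioconvergent SN1 substitution of electron-rich benzylic alcohols or in situ quinone methides, including alkenylations with ortho-hydroxystyrenes, which has not been shown for a donor-free alkoxybenzylic cation with a chromene C3–H.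

**Step 5**
Reactants: 9 1-{3-[(1S)-1-[2,6-dimethoxy-4-(2-methylbut-3-yn-2-yloxy)phenyl]ethyl]-5-hydroxy-7-methoxy-2,2-dimethyl-2H-chromen-6-yl}ethan-1-one
Product: 12 1-{3-[(1S)-1-(5,7-dimethoxy-2,2-dimethyl-2H-chromen-6-yl)ethyl]-5-hydroxy-7-methoxy-2,2-dimethyl-2H-chromen-6-yl}ethan-1-one, via ortho-allenylphenol 10 (not isolated), via ortho-quinone methide 11 (not isolated)
Conditions: PhNEt2, 140 °C, N2, BHT (cat.), 8–12 h
Reagents that add atoms: none
Why: Thermal aryl propargyl ether Claisen rearrangement and enolisation give 10, a 1,5-H shift gives 11 and oxa-6π electrocyclisation closes the pyran; the two ortho positions are constitutionally equivalent so a single chromene forms, and the stereocentre is not involved under these neutral conditions.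

**Compound list**
1 | 1-(2,4-dihydroxy-6-methoxyphenyl)ethan-1-one | CC(=O)c1c(O)cc(O)cc1OC | starting material
2 | 3-methylbut-2-enal (prenal) | CC(C)=CC=O | starting material
3 | 1-(5-hydroxy-7-methoxy-2,2-dimethyl-2H-chromen-6-yl)ethan-1-one | COc1cc2c(c(O)c1C(C)=O)C=CC(C)(C)O2 | intermediate
4 | 1-(4-hydroxy-2,6-dimethoxyphenyl)ethan-1-one | CC(=O)c1c(OC)cc(O)cc1OC | starting material
5 | 3-chloro-3-methylbut-1-yne | CC(C)(Cl)C#C | starting material
6 | 1-[2,6-dimethoxy-4-(2-methylbut-3-yn-2-yloxy)phenyl]ethan-1-one | CC(=O)c1c(OC)cc(OC(C)(C)C#C)cc1OC | intermediate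
7 | rac-1-[2,6-dimethoxy-4-(2-methylbut-3-yn-2-yloxy)phenyl]ethan-1-ol | CC(O)c1c(OC)cc(OC(C)(C)C#C)cc1OC | intermediate
8 | 1-[2,6-dimethoxy-4-(2-methylbut-3-yn-2-yloxy)phenyl]ethylium, ion-paired with the catalyst anion | C[CH+]c1c(OC)cc(OC(C)(C)C#C)cc1OC | intermediate (not isolated)
9 | 1-{3-[(1S)-1-[2,6-dimethoxy-4-(2-methylbut-3-yn-2-yloxy)phenyl]ethyl]-5-hydroxy-7-methoxy-2,2-dimethyl-2H-chromen-6-yl}ethan-1-one | COc1cc2c(c(O)c1C(C)=O)C=C([C@H](C)c1c(OC)cc(OC(C)(C)C#C)cc1OC)C(C)(C)O2 | intermediate
10 | 1-{3-[(1S)-1-[4-hydroxy-2,6-dimethoxy-3-(3-methylbuta-1,2-dien-1-yl)phenyl]ethyl]-5-hydroxy-7-methoxy-2,2-dimethyl-2H-chromen-6-yl}ethan-1-one | COc1cc2c(c(O)c1C(C)=O)C=C([C@H](C)c1c(OC)cc(O)c(C=C=C(C)C)c1OC)C(C)(C)O2 | intermediate (not isolated)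
11 | 4-[(1S)-1-(6-acetyl-5-hydroxy-7-methoxy-2,2-dimethyl-2H-chromen-3-yl)ethyl]-3,5-dimethoxy-6-(3-methylbut-2-en-1-ylidene)cyclohexa-2,4-dien-1-one | COc1cc2c(c(O)c1C(C)=O)C=C([C@H](C)C1=C(OC)C(=CC=C(C)C)C(=O)C=C1OC)C(C)(C)O2 | intermediate (not isolated)
12 | 1-{3-[(1S)-1-(5,7-dimethoxy-2,2-dimethyl-2H-chromen-6-yl)ethyl]-5-hydroxy-7-methoxy-2,2-dimethyl-2H-chromen-6-yl}ethan-1-one | COc1cc2c(c(O)c1C(C)=O)C=C([C@H](C)c1c(OC)cc3c(c1OC)C=CC(C)(C)O3)C(C)(C)O2 | target

**Totals**
Total step count: 5. Longest linear sequence: 4 (steps 2, 3, 4, 5, from 4 to 12); step 1 is the one-step side branch.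

**Three steps most likely to fail**

Step 4 (the proposed new coupling). The risks are low enantioselectivity from a cation with no hydrogen-bond handle, and competing reactions of cation 8: self-etherification, elimination to the styrene and its dimerisation, or attack at hindered arene positions. The fallback sets out from 3 and 7. Diphenyl phosphate (10 mol %) or TsOH·H2O (5 mol %) in CH2Cl2 at 0 °C, with 3 in excess and 7 added slowly, gives the racemate of 9 F1. This uses the established acid-catalysed dehydrative cation–olefin (Friedel–Crafts-type alkenylation) reactivity of electron-rich benzylic alcohols, with no demand on the counter-anion. Preparative chiral SFC on an amylose carbamate phase then separates 9 from the (R)-enantiomer of 9 F2, so stereochemistry comes from separation instead of catalysis. The fallback comes back to the route at 9.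

Step 1 (regiochemistry of the chromenylation). Condensation could also occur at the carbon between the 4-OH and the methoxy group, or close through the chelated hydroxyl. The fallback sets out from 1. The non-chelated 4-OH is alkylated selectively with 5 (K2CO3, KI, CuI cat., acetone, 56 °C) to give 1-[2-hydroxy-6-methoxy-4-(2-methylbut-3-yn-2-yloxy)phenyl]ethan-1-one F3. Heating F3 in PhNEt2 at 160 °C brings about a propargyl Claisen rearrangement to the carbon between the ether oxygen and the chelated hydroxyl (bond fixation by the hydrogen-bonded acetyl), followed by oxa-6π closure. The fallback comes back to the route at 3.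

Step 5 (late-stage thermal cascade on the full skeleton). Prolonged heating of the acid- and heat-sensitive bis-chromene could cause decomposition or incomplete conversion. The fallback sets out from 6 and closes the second pyran before the coupling. Ketone 6 is heated in PhNEt2 at 160 °C to give 1-(5,7-dimethoxy-2,2-dimethyl-2H-chromen-6-yl)ethan-1-one F4. NaBH4 in MeOH reduces it to rac-1-(5,7-dimethoxy-2,2-dimethyl-2H-chromen-6-yl)ethan-1-ol F5. F5 is then coupled with 3 under the step 4 conditions, with 3 raised to 4 equiv and slower addition because F5 carries its own chromene olefin. The fallback comes back to the route directly at 12.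

**Further compounds**
F1 | step 4 | rac-1-{3-[1-[2,6-dimethoxy-4-(2-methylbut-3-yn-2-yloxy)phenyl]ethyl]-5-hydroxy-7-methoxy-2,2-dimethyl-2H-chromen-6-yl}ethan-1-one | COc1cc2c(c(O)c1C(C)=O)C=C(C(C)c1c(OC)cc(OC(C)(C)C#C)cc1OC)C(C)(C)O2
F2 | step 4 | 1-{3-[(1R)-1-[2,6-dimethoxy-4-(2-methylbut-3-yn-2-yloxy)phenyl]ethyl]-5-hydroxy-7-methoxy-2,2-dimethyl-2H-chromen-6-yl}ethan-1-one | COc1cc2c(c(O)c1C(C)=O)C=C([C@@H](C)c1c(OC)cc(OC(C)(C)C#C)cc1OC)C(C)(C)O2
F3 | step 1 | 1-[2-hydroxy-6-methoxy-4-(2-methylbut-3-yn-2-yloxy)phenyl]ethan-1-one | CC(=O)c1c(O)cc(OC(C)(C)C#C)cc1OC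
F4 | step 5 | 1-(5,7-dimethoxy-2,2-dimethyl-2H-chromen-6-yl)ethan-1-one | COc1cc2c(c(OC)c1C(C)=O)C=CC(C)(C)O2
F5 | step 5 | rac-1-(5,7-dimethoxy-2,2-dimethyl-2H-chromen-6-yl)ethan-1-ol | COc1cc2c(c(OC)c1C(C)O)C=CC(C)(C)O2
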